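## Retrosynthetic overview

1. The target is two (7S,8R,8′S)-olivil units joined by a biaryl bond between the C7 aryl ring of unit A and the benzyl ring of unit B. Locants: C7 = ArCH–O, C8 = CH bearing C9H2OH, C8′ = carbinol carbon bearing the benzyl carbon C7′, C9′ = ring OCH2.
2. The strategy rests on the oxolane ring of unit B: C9 on C8 and C7′ on C8′ sit cis on adjacent ring carbons and trans to the C7 aryl group. Both are taken from one alkyne held as a cyclobutene cis-fused across C8–C8′. Disconnecting C8–C9 and C8′–C7′ gives an aryl alkyne and (S)-3-benzyloxy-5-aryl-2(5H)-furanone; cleaving C9=C7′ afterwards releases the two side chains.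
3. The alkyne is the ethynyl biaryl that already carries unit A. Suzuki coupling builds the biaryl and a Seyferth–Gilbert (Ohira–Bestmann) homologation the alkyne. The oxolane of unit A comes from an Evans syn aldol (C7, C8), lactonisation, enolate benzylation and hydroxylation (C8′), and lactone-to-ether reduction.
4. The butenolide comes from catalytic asymmetric 2-(ethoxycarbonyl)allylation of O-benzylvanillin, ozonolysis to the enol and base-free O-benzylation.
5. Ring order: lactone A, oxolane A, butenolide B, cyclobutene on B (key step), ring cleavage, oxolane B. The C7′ oxygen is removed ionically together with the lactol reduction, followed by desilylation and hydrogenolysis.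

Key step: step 17

Assumption: in step 14 the ligand antipode named is taken to be the one that delivers the 5S lactone from aryl aldehydes; if the opposite sense is found, the enantiomeric ligand is used.

## Route

Step 1
Reactants: 1 (S)-4-benzyloxazolidin-2-one; 2 methyl 4-chloro-4-oxobutanoate
Product: 3 (S)-4-benzyl-3-(4-methoxy-4-oxobutanoyl)oxazolidin-2-one
Conditions: n-BuLi, THF, −78 °C; then 2, −78 to 0 °C
Reagents that add atoms: none
Why: N-acylation of the lithiated oxazolidinone by the acid chloride, which is far more electrophilic than the methyl ester at the other end of the chain.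

Step 2
Reactants: 4 5-bromovanillin
Product: 5 4-benzyloxy-3-bromo-5-methoxybenzaldehyde
Conditions: BnBr, K2CO3, DMF, rt
Reagents that add atoms: benzyl bromide, BrCc1ccccc1
Why: Williamson ether synthesis on the phenoxide, which leaves the aldehyde and the aryl bromide untouched.

Step 3
Reactants: 3 imide; 5 4-benzyloxy-3-bromo-5-methoxybenzaldehyde
Product: 7 (S)-4-benzyl-3-[(2S,3S)-2-(4-benzyloxy-3-bromo-5-methoxyphenyl)-5-oxooxolane-3-carbonyl]oxazolidin-2-one, via aldol adduct 6 (not isolated)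
Conditions: Bu2BOTf, iPr2NEt, CH2Cl2, −78 to 0 °C; 5, −78 to 0 °C; H2O2, pH 7 buffer, MeOH; then CSA (cat.), CH2Cl2, rt
Reagents that add atoms: none
Why: Evans syn aldol reaction, in which the Z boron enolate formed at the imide α-CH2 adds through a Zimmerman–Traxler chair on the face fixed by the (S)-benzyl auxiliary to give the 7S,8S syn adduct, whose benzylic hydroxyl then closes on the methyl ester to the γ-lactone with the C7 aryl and C8 acyl groups trans.

Step 4
Reactants: 7 lactone imide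
Product: 8 (4R,5S)-5-(4-benzyloxy-3-bromo-5-methoxyphenyl)-4-(hydroxymethyl)oxolan-2-one
Conditions: NaBH4, THF/H2O (4:1), 0 °C to rt; pH 7 phosphate quench
Reagents that add atoms: none
Why: Reductive cleavage of the N-acyl oxazolidinone, in which borohydride takes the activated exocyclic imide carbonyl to the primary alcohol C9 while the much less electrophilic γ-lactone is left, and the neutral quench keeps the hydroxymethyl lactone from translactonising.

Step 5
Reactants: 8 hydroxymethyl lactone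
Product: 9 (4R,5S)-5-(4-benzyloxy-3-bromo-5-methoxyphenyl)-4-[(tert-butyldiphenylsilyloxy)methyl]oxolan-2-one
Conditions: TBDPSCl, imidazole, DMF, 0 °C to rt
Reagents that add atoms: tert-butyl(chloro)diphenylsilane, CC(C)(C)[Si](Cl)(c1ccccc1)c1ccccc1
Why: Silylation of the primary alcohol under weakly basic conditions gives an ether that is inert to the enolate, hydride and Lewis acid steps that follow and that shields the upper face of the lactone enolate.

Step 6
Reactants: 10 4-benzyloxy-3-methoxybenzyl alcohol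
Product: 11 4-benzyloxy-3-methoxybenzyl bromide
Conditions: PBr3, Et2O, 0 °C; used directly
Reagents that add atoms: phosphorus tribromide, BrP(Br)Br
Why: SN2 bromination of the benzylic alcohol through its phosphite ester, with the labile electron-rich bromide taken on without storage.

Step 7
Reactants: 9 silyl ether lactone; 11 4-benzyloxy-3-methoxybenzyl bromide
Product: 12 (3S,4R,5S)-3-(4-benzyloxy-3-methoxybenzyl)-5-(4-benzyloxy-3-bromo-5-methoxyphenyl)-4-[(tert-butyldiphenylsilyloxy)methyl]oxolan-2-one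
Conditions: LiHMDS, THF, −78 °C; then 11, −78 to −40 °C
Reagents that add atoms: none
Why: Alkylation of the lactone lithium enolate, where the benzyl bromide should enter anti to the C8 silyloxymethyl group (trans product) and where the configuration of the new centre is not critical because it is re-made in step 8.

Step 8
Reactants: 12 α-benzyl lactone
Product: 13 (3S,4R,5S)-3-(4-benzyloxy-3-methoxybenzyl)-5-(4-benzyloxy-3-bromo-5-methoxyphenyl)-4-[(tert-butyldiphenylsilyloxy)methyl]-3-hydroxyoxolan-2-one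
Conditions: KHMDS, THF, −78 °C; then 2-(phenylsulfonyl)-3-phenyloxaziridine, −78 °C; NH4Cl
Reagents that add atoms: 2-(phenylsulfonyl)-3-phenyloxaziridine, O=S(=O)(c1ccccc1)N1OC1c1ccccc1
Why: Davis enolate hydroxylation, in which the oxaziridine should deliver oxygen to the tetrasubstituted potassium enolate on the face anti to the adjacent C8 CH2OTBDPS group, setting C8′ with the hydroxyl trans to C9 (cis to the C7 aryl) and the benzyl group cis to C9 as in olivil.

Step 9
Reactants: 13 α-hydroxy lactone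
Product: 14 lactol of 13 (oxolan-2-ol, anomer mixture)
Conditions: DIBAL-H (3 equiv), CH2Cl2, −78 °C; Rochelle salt
Reagents that add atoms: none
Why: Partial reduction of the γ-lactone to the lactol through the aluminium hemiacetal, which is stable at −78 °C, with one equivalent of hydride consumed by the tertiary alcohol.

Step 10
Reactants: 14 lactol
Product: 15 (3S,4R,5S)-3-(4-benzyloxy-3-methoxybenzyl)-5-(4-benzyloxy-3-bromo-5-methoxyphenyl)-4-[(tert-butyldiphenylsilyloxy)methyl]oxolan-3-ol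
Conditions: Et3SiH, BF3·OEt2, CH2Cl2, −78 °C
Reagents that add atoms: none
Why: Ionic hydrogenation of the lactol through the cyclic oxocarbenium ion, which creates no stereocentre and at −78 °C should not ionise the benzylic C7–O bond of the bromine-deactivated aryl ring.

Step 11
Reactants: 5 4-benzyloxy-3-bromo-5-methoxybenzaldehyde
Product: 16 4-benzyloxy-3-methoxy-5-(4,4,5,5-tetramethyl-1,3,2-dioxaborolan-2-yl)benzaldehyde
Conditions: B2pin2, Pd(dppf)Cl2 (cat.), KOAc, dioxane, 90 °C
Reagents that add atoms: bis(pinacolato)diboron, CC1(C)OB(OC1(C)C)B1OC(C)(C)C(C)(C)O1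
Why: Miyaura borylation of the aryl bromide, which tolerates the aldehyde because acetate is too weak a base to start a Suzuki coupling of the product.

Step 12
Reactants: 15 unit A aryl bromide; 16 aryl boronate
Product: 17 4-benzyloxy-3-{2-benzyloxy-5-[(2S,3R,4S)-4-(4-benzyloxy-3-methoxybenzyl)-3-[(tert-butyldiphenylsilyloxy)methyl]-4-hydroxyoxolan-2-yl]-3-methoxyphenyl}-5-methoxybenzaldehyde
Conditions: Pd(OAc)2 (cat.), SPhos, K3PO4, toluene/H2O (10:1), 80 °C
Reagents that add atoms: none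
Why: Suzuki–Miyaura coupling with a dialkylbiarylphosphine ligand, which forms the 2,2′-dialkoxy biaryl bond without a statistical step and leaves the tertiary alcohol, silyl ether and aldehyde alone.

Step 13
Reactants: 17 biaryl aldehyde; 18 dimethyl (1-diazo-2-oxopropyl)phosphonate
Product: 19 ethynyl biaryl carrying unit A (17 with C≡CH in place of CHO)
Conditions: K2CO3, MeOH/THF (1:1), 0 °C to rt
Reagents that add atoms: none
Why: Ohira–Bestmann modification of the Seyferth–Gilbert homologation, in which methanolysis of 18 gives the diazomethylphosphonate anion that converts the aldehyde through a diazoalkene and 1,2-hydride shift of the alkylidene carbene into the terminal alkyne.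

Step 14
Reactants: 20 4-benzyloxy-3-methoxybenzaldehyde; 21 ethyl 2-(bromomethyl)acrylate
Product: 24 (S)-5-(4-benzyloxy-3-methoxyphenyl)-3-methyleneoxolan-2-one, via silyl ether 22 (not isolated), via hydroxy ester 23 (not isolated)
Conditions: CrCl2 (10 mol %), (S,S)-carbazole bis(oxazoline) ligand (12 mol %), Mn, TMSCl, THF, rt; then 1 M HCl, THF, rt
Reagents that add atoms: chlorotrimethylsilane, C[Si](C)(C)Cl (silyl group present only in intermediate 22)
Why: Catalytic asymmetric Nozaki–Hiyama–Kishi 2-(alkoxycarbonyl)allylation, in which the ligand-bound allylchromium(III) species adds to one face of the aldehyde to set C7 as S, manganese and TMSCl turn the chromium over, and acid removes the silyl group so that the alcohol closes on the ester.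

Step 15
Reactants: 24 α-methylene lactone
Product: 25 (S)-5-(4-benzyloxy-3-methoxyphenyl)-3-hydroxyfuran-2(5H)-one
Conditions: O3 (titrated solution in CH2Cl2, 1.1 equiv), −78 °C; Me2S, −78 °C to rt
Reagents that add atoms: ozone, [O-][O+]=O
Why: Ozonolysis of the 1,1-disubstituted alkene, which reacts faster than the alkoxyarene when ozone is dosed, gives the α-keto lactone that tautomerises to the enol through C8 only, so C7 is not touched.

Step 16
Reactants: 25 enol lactone
Product: 26 (S)-3-benzyloxy-5-(4-benzyloxy-3-methoxyphenyl)furan-2(5H)-one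
Conditions: BnOH, PPh3, DIAD, THF, 0 °C to rt
Reagents that add atoms: benzyl alcohol, OCc1ccccc1
Why: Mitsunobu O-alkylation of the acidic enol under neutral conditions, chosen because a base could remove the benzylic, vinylogously acidic C7 hydrogen of the product and racemise it.

Step 17
Reactants: 19 ethynyl biaryl carrying unit A; 26 (S)-3-benzyloxy-5-aryl butenolide
Product: 27 (1R,4S,5R)-1-benzyloxy-4-(4-benzyloxy-3-methoxyphenyl)-3-oxabicyclo[3.2.0]hept-6-en-2-one carrying at C7 the benzyloxy-methoxy-phenyl ring of the unit A biaryl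
Conditions: 26 (2 equiv), thioxanthone (20 mol %), degassed CH2Cl2 (0.02 M in 19), hν 385 nm (LED), −20 °C; stopped before 19 is fully consumed
Reagents that add atoms: none
Why: Proposed new method: thioxanthone (triplet energy about 65 kcal/mol), excited at 385 nm where neither partner absorbs, should pass its triplet energy to the aryl alkyne of 19 and not to butenolide 26, whose own triplet could divert to 1,2-aryl migration; the alkyne triplet bonds through its terminal carbon C9 to the β-carbon C8 of 26 to give a 1,4-biradical (aryl-conjugated vinyl radical at C7′, captodative radical at C8′ flanked by the benzyloxy group and the lactone carbonyl), which closes C7′–C8′ after intersystem crossing. The closest known reactions are the [2+2] photocycloaddition of 5-substituted 2(5H)-furanones with acetylene and alkenes anti to the 5-substituent and the triplet-sensitised [2+2] of aryl alkynes with alkenes to 1-aryl cyclobutenes. The cyclobutene ring closes by recombination of the 1,4-biradical (stepwise [2+2]) and can only be cis-fused to the five-membered lactone. C8 is set in the first bond formation, on the face anti to the aryl group on the adjacent C7, and C8′ follows from the enforced cis fusion, so C9 and C7′ end up cis to each other and trans to the C7 aryl with the C8′ oxygen cis to it. The step needs head-to-head regiochemistry (C9 to C8, C7′ to C8′), which the more stable biradical should secure, and anti facial selectivity, which the C7 aryl group next to the carbon attacked first should secure; the tertiary alcohol, silyl ether and benzyl ethers of unit A do not absorb at this wavelength.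

Step 18
Reactants: 27 cyclobutene-fused lactone
Product: 29 C9,C7′-diol lactone (unit B) on the unit A biaryl, via keto aldehyde 28 (not isolated)
Conditions: O3, CH2Cl2/MeOH (4:1), Sudan Red 7B, −78 °C; then NaBH4, −78 to −10 °C; AcOH
Reagents that add atoms: ozone, [O-][O+]=O
Why: Ozonolysis with reductive work-up, in which the strained electron-rich aryl cyclobutene C9=C7′ is cleaved far faster than the alkoxyarenes react and borohydride added cold reduces the peroxide, the C9 aldehyde and the C7′ aryl ketone before the β-keto lactone can fragment or C8 can epimerise, the C7′ carbinol forming as an epimer mixture that is removed in step 21.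

Step 19
Reactants: 29 diol lactone
Product: 30 C9 tert-butyldiphenylsilyl ether of 29
Conditions: TBDPSCl, imidazole, CH2Cl2/DMF, 0 °C
Reagents that add atoms: tert-butyl(chloro)diphenylsilane, CC(C)(C)[Si](Cl)(c1ccccc1)c1ccccc1
Why: Silylation selective for the primary C9 alcohol over the hindered secondary C7′ and the tertiary alcohols, with imidazole too weak a base to cause retro-aldol loss of the C7′ carbinol or translactonisation.

Step 20
Reactants: 30 silyl ether lactone
Product: 31 lactol of 30 (C9′ hemiacetal, anomer mixture)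
Conditions: DIBAL-H (4 equiv), CH2Cl2, −78 °C; Rochelle salt
Reagents that add atoms: none
Why: Partial reduction of the α-benzyloxy γ-lactone to the lactol through the aluminium hemiacetal stable at −78 °C, the free alcohols being held as aluminium alkoxides.

Step 21
Reactants: 31 lactol
Product: 32 bis-oxolane with C7′H2, both C9 alcohols as silyl ethers and unit B in the (7S,8R,8′S) configuration
Conditions: Et3SiH (10 equiv), BF3·OEt2, CH2Cl2, −78 to −40 °C
Reagents that add atoms: none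
Why: Ionic hydrogenation, in which BF3 ionises the lactol to the cyclic oxocarbenium ion and, on warming, the C7′ benzylic alcohol to the p-benzyloxybenzyl cation and triethylsilane reduces both without forming a stereocentre, the C9 silyl ether being too poor a nucleophile to close a 7′,9-ether and the aryl oxolane C7–O bonds ionising more slowly than the free benzylic alcohol.

Step 22
Reactants: 32 bis-silyl ether
Product: 33 pentabenzyl ether of the target (both C9 alcohols free)
Conditions: TBAF, THF, rt; NH4Cl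
Reagents that add atoms: none
Why: Fluoride-induced desilylation driven by Si–F bond formation frees both primary C9 alcohols and leaves the benzyl ethers in place.

Step 23
Reactants: 33 pentabenzyl ether
Product: 34 CNP0269573.1 (target)
Conditions: H2 (1 atm), Pd(OH)2/C, EtOAc/MeOH, rt; stopped when debenzylation is complete
Reagents that add atoms: none
Why: Catalytic hydrogenolysis of the four aryl benzyl ethers and the tertiary benzyl ether, with the cyclic benzylic C7–O bonds, being dialkyl ethers inside a ring, expected to cleave much more slowly.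

## Compound list

1 | (S)-4-benzyloxazolidin-2-one | O=C1N[C@@H](Cc2ccccc2)CO1 | starting material
2 | methyl 4-chloro-4-oxobutanoate | COC(=O)CCC(Cl)=O | starting material
3 | (S)-4-benzyl-3-(4-methoxy-4-oxobutanoyl)oxazolidin-2-one | COC(=O)CCC(=O)N1[C@@H](Cc2ccccc2)COC1=O | intermediate
4 | 5-bromovanillin (3-bromo-4-hydroxy-5-methoxybenzaldehyde) | COc1cc(C=O)cc(Br)c1O | starting material
5 | 4-benzyloxy-3-bromo-5-methoxybenzaldehyde | COc1cc(C=O)cc(Br)c1OCc1ccccc1 | intermediate
6 | syn aldol adduct, methyl (3S)-3-[(S)-(4-benzyloxy-3-bromo-5-methoxyphenyl)(hydroxy)methyl]-4-[(S)-4-benzyl-2-oxooxazolidin-3-yl]-4-oxobutanoate | COC(=O)C[C@@H]([C@H](O)c1cc(OC)c(OCc2ccccc2)c(Br)c1)C(=O)N1[C@@H](Cc2ccccc2)COC1=O | intermediate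
7 | (S)-4-benzyl-3-[(2S,3S)-2-(4-benzyloxy-3-bromo-5-methoxyphenyl)-5-oxooxolane-3-carbonyl]oxazolidin-2-one (aryl and acyl trans) | C1C(=O)O[C@H](c2cc(OC)c(OCc3ccccc3)c(Br)c2)[C@H]1C(=O)N1[C@@H](Cc2ccccc2)COC1=O | intermediate
8 | (4R,5S)-5-(4-benzyloxy-3-bromo-5-methoxyphenyl)-4-(hydroxymethyl)oxolan-2-one | C1C(=O)O[C@H](c2cc(OC)c(OCc3ccccc3)c(Br)c2)[C@H]1CO | intermediate
9 | (4R,5S)-5-(4-benzyloxy-3-bromo-5-methoxyphenyl)-4-[(tert-butyldiphenylsilyloxy)methyl]oxolan-2-one | C1C(=O)O[C@H](c2cc(OC)c(OCc3ccccc3)c(Br)c2)[C@H]1CO[Si](c2ccccc2)(c2ccccc2)C(C)(C)C | intermediate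
10 | 4-benzyloxy-3-methoxybenzyl alcohol | COc1cc(CO)ccc1OCc1ccccc1 | starting material
11 | 4-benzyloxy-3-methoxybenzyl bromide | COc1cc(CBr)ccc1OCc1ccccc1 | intermediate
12 | (3S,4R,5S)-3-(4-benzyloxy-3-methoxybenzyl)-5-(4-benzyloxy-3-bromo-5-methoxyphenyl)-4-[(tert-butyldiphenylsilyloxy)methyl]oxolan-2-one (benzyl trans to the C4 substituent) | COc1cc(C[C@@H]2C(=O)O[C@H](c3cc(OC)c(OCc4ccccc4)c(Br)c3)[C@H]2CO[Si](c3ccccc3)(c3ccccc3)C(C)(C)C)ccc1OCc1ccccc1 | intermediate
13 | (3S,4R,5S)-3-(4-benzyloxy-3-methoxybenzyl)-5-(4-benzyloxy-3-bromo-5-methoxyphenyl)-4-[(tert-butyldiphenylsilyloxy)methyl]-3-hydroxyoxolan-2-one (3-OH cis to the 5-aryl, 3-benzyl cis to the 4-CH2OSi group) | COc1cc(C[C@@]2(O)C(=O)O[C@H](c3cc(OC)c(OCc4ccccc4)c(Br)c3)[C@H]2CO[Si](c3ccccc3)(c3ccccc3)C(C)(C)C)ccc1OCc1ccccc1 | intermediate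
14 | lactol of 13, (3S,4R,5S)-3-(4-benzyloxy-3-methoxybenzyl)-5-(4-benzyloxy-3-bromo-5-methoxyphenyl)-4-[(tert-butyldiphenylsilyloxy)methyl]oxolane-2,3-diol, anomer mixture | COc1cc(C[C@@]2(O)C(O)O[C@H](c3cc(OC)c(OCc4ccccc4)c(Br)c3)[C@H]2CO[Si](c3ccccc3)(c3ccccc3)C(C)(C)C)ccc1OCc1ccccc1 | intermediate
15 | (3S,4R,5S)-3-(4-benzyloxy-3-methoxybenzyl)-5-(4-benzyloxy-3-bromo-5-methoxyphenyl)-4-[(tert-butyldiphenylsilyloxy)methyl]oxolan-3-ol (unit A, 7S,8R,8′S) | COc1cc(C[C@@]2(O)CO[C@H](c3cc(OC)c(OCc4ccccc4)c(Br)c3)[C@H]2CO[Si](c3ccccc3)(c3ccccc3)C(C)(C)C)ccc1OCc1ccccc1 | intermediate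
16 | 4-benzyloxy-3-methoxy-5-(4,4,5,5-tetramethyl-1,3,2-dioxaborolan-2-yl)benzaldehyde | COc1cc(C=O)cc(B2OC(C)(C)C(C)(C)O2)c1OCc1ccccc1 | intermediate
17 | 4-benzyloxy-3-{2-benzyloxy-5-[(2S,3R,4S)-4-(4-benzyloxy-3-methoxybenzyl)-3-[(tert-butyldiphenylsilyloxy)methyl]-4-hydroxyoxolan-2-yl]-3-methoxyphenyl}-5-methoxybenzaldehyde | COc1cc(C[C@@]2(O)CO[C@H](c3cc(OC)c(OCc4ccccc4)c(-c4cc(C=O)cc(OC)c4OCc4ccccc4)c3)[C@H]2CO[Si](c3ccccc3)(c3ccccc3)C(C)(C)C)ccc1OCc1ccccc1 | intermediate
18 | dimethyl (1-diazo-2-oxopropyl)phosphonate | COP(=O)(OC)C(=[N+]=[N-])C(C)=O | starting material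
19 | ethynyl biaryl carrying unit A: 17 with C≡CH in place of CHO | COc1cc(C[C@@]2(O)CO[C@H](c3cc(OC)c(OCc4ccccc4)c(-c4cc(C#C)cc(OC)c4OCc4ccccc4)c3)[C@H]2CO[Si](c3ccccc3)(c3ccccc3)C(C)(C)C)ccc1OCc1ccccc1 | intermediate
20 | 4-benzyloxy-3-methoxybenzaldehyde (O-benzylvanillin) | COc1cc(C=O)ccc1OCc1ccccc1 | starting material
21 | ethyl 2-(bromomethyl)acrylate | C=C(CBr)C(=O)OCC | starting material
22 | ethyl (S)-4-(4-benzyloxy-3-methoxyphenyl)-2-methylene-4-(trimethylsilyloxy)butanoate | C=C(C[C@H](O[Si](C)(C)C)c1ccc(OCc2ccccc2)c(OC)c1)C(=O)OCC | intermediate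
23 | ethyl (S)-4-(4-benzyloxy-3-methoxyphenyl)-4-hydroxy-2-methylenebutanoate | C=C(C[C@H](O)c1ccc(OCc2ccccc2)c(OC)c1)C(=O)OCC | intermediate
24 | (S)-5-(4-benzyloxy-3-methoxyphenyl)-3-methyleneoxolan-2-one | O=C1O[C@H](c2ccc(OCc3ccccc3)c(OC)c2)CC1=C | intermediate
25 | (S)-5-(4-benzyloxy-3-methoxyphenyl)-3-hydroxyfuran-2(5H)-one | O=C1O[C@H](c2ccc(OCc3ccccc3)c(OC)c2)C=C1O | intermediate
26 | (S)-3-benzyloxy-5-(4-benzyloxy-3-methoxyphenyl)furan-2(5H)-one | O=C1O[C@H](c2ccc(OCc3ccccc3)c(OC)c2)C=C1OCc1ccccc1 | intermediate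
27 | cyclobutene-fused lactone: (1R,4S,5R)-1-benzyloxy-4-(4-benzyloxy-3-methoxyphenyl)-3-oxabicyclo[3.2.0]hept-6-en-2-one with C7 bonded to the 4-benzyloxy-3-methoxy-5-aryl-phenyl ring of the unit A biaryl (C9 and C7′ cis, both trans to the C7 aryl) | COc1cc(C[C@@]2(O)CO[C@H](c3cc(OC)c(OCc4ccccc4)c(-c4cc(C5=C[C@@H]6[C@@H](c7ccc(OCc8ccccc8)c(OC)c7)OC(=O)[C@]56OCc5ccccc5)cc(OC)c4OCc4ccccc4)c3)[C@H]2CO[Si](c3ccccc3)(c3ccccc3)C(C)(C)C)ccc1OCc1ccccc1 | intermediate
28 | keto aldehyde: unit B as γ-lactone (C9′ carbonyl, ring O on C7) with 8′-benzyloxy, 8′-aroyl (C7′=O, aryl = biaryl ring) and 8-formyl groups, 7S,8R,8′R | COc1cc(C[C@@]2(O)CO[C@H](c3cc(OC)c(OCc4ccccc4)c(-c4cc(C(=O)[C@@]5(OCc6ccccc6)C(=O)O[C@H](c6ccc(OCc7ccccc7)c(OC)c6)[C@H]5C=O)cc(OC)c4OCc4ccccc4)c3)[C@H]2CO[Si](c3ccccc3)(c3ccccc3)C(C)(C)C)ccc1OCc1ccccc1 | intermediate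
29 | diol lactone: 28 with C9H2OH and C7′H(OH) (C7′ epimers), 7S,8R,8′R | COc1cc(C[C@@]2(O)CO[C@H](c3cc(OC)c(OCc4ccccc4)c(-c4cc(C(O)[C@@]5(OCc6ccccc6)C(=O)O[C@H](c6ccc(OCc7ccccc7)c(OC)c6)[C@H]5CO)cc(OC)c4OCc4ccccc4)c3)[C@H]2CO[Si](c3ccccc3)(c3ccccc3)C(C)(C)C)ccc1OCc1ccccc1 | intermediate
30 | 29 with the unit B C9 alcohol as tert-butyldiphenylsilyl ether | COc1cc(C[C@@]2(O)CO[C@H](c3cc(OC)c(OCc4ccccc4)c(-c4cc(C(O)[C@@]5(OCc6ccccc6)C(=O)O[C@H](c6ccc(OCc7ccccc7)c(OC)c6)[C@H]5CO[Si](c6ccccc6)(c6ccccc6)C(C)(C)C)cc(OC)c4OCc4ccccc4)c3)[C@H]2CO[Si](c3ccccc3)(c3ccccc3)C(C)(C)C)ccc1OCc1ccccc1 | intermediate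
31 | lactol of 30 (C9′ hemiacetal, anomer mixture) | COc1cc(C[C@@]2(O)CO[C@H](c3cc(OC)c(OCc4ccccc4)c(-c4cc(C(O)[C@@]5(OCc6ccccc6)C(O)O[C@H](c6ccc(OCc7ccccc7)c(OC)c6)[C@H]5CO[Si](c6ccccc6)(c6ccccc6)C(C)(C)C)cc(OC)c4OCc4ccccc4)c3)[C@H]2CO[Si](c3ccccc3)(c3ccccc3)C(C)(C)C)ccc1OCc1ccccc1 | intermediate
32 | bis-oxolane: both units (7S,8R,8′S), C7′H2 in unit B, unit B 8′-O-benzyl, both C9 O-TBDPS, four aryl O-benzyl, unit A 8′-OH free | COc1cc(C[C@@]2(O)CO[C@H](c3cc(OC)c(OCc4ccccc4)c(-c4cc(C[C@@]5(OCc6ccccc6)CO[C@H](c6ccc(OCc7ccccc7)c(OC)c6)[C@H]5CO[Si](c6ccccc6)(c6ccccc6)C(C)(C)C)cc(OC)c4OCc4ccccc4)c3)[C@H]2CO[Si](c3ccccc3)(c3ccccc3)C(C)(C)C)ccc1OCc1ccccc1 | intermediate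
33 | pentabenzyl ether of the target (32 with both C9 alcohols free) | COc1cc(C[C@@]2(O)CO[C@H](c3cc(OC)c(OCc4ccccc4)c(-c4cc(C[C@@]5(OCc6ccccc6)CO[C@H](c6ccc(OCc7ccccc7)c(OC)c6)[C@H]5CO)cc(OC)c4OCc4ccccc4)c3)[C@H]2CO)ccc1OCc1ccccc1 | intermediate
34 | CNP0269573.1, the 5,5′-linked bis-olivil (both units 7S,8R,8′S) | COc1cc(C[C@@]2(O)CO[C@H](c3cc(OC)c(O)c(-c4cc(C[C@@]5(O)CO[C@H](c6ccc(O)c(OC)c6)[C@H]5CO)cc(OC)c4O)c3)[C@H]2CO)ccc1O | target

## Step count and risks

Total steps: 23. Longest linear sequence: 17 steps (1, 3, 4, 5, 7, 8, 9, 10, 12, 13, 17, 18, 19, 20, 21, 22, 23).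

Steps most likely to fail:

Step 17 (photocycloaddition). What may go wrong: addition on the face syn to the C7 aryl group, first bond formation at the wrong alkyne carbon (head-to-tail adduct), onward sensitisation of the aryl cyclobutene product leading to a second cycloaddition or ring opening, and aryl migration in the butenolide if it is sensitised instead of the alkyne. Fallback by known enolate chemistry, setting out from 17 and 20 and returning at 34: aldehyde 17 is reduced with NaBH4 to the biaryl benzylic alcohol F1, which CBr4 and PPh3 convert into the biaryl benzylic bromide F2. In parallel 20 is taken through the conditions of steps 3 to 5 in place of 5: the syn aldol with 3 gives the aldol adduct F3, which closes to the lactone imide F4; borohydride gives the hydroxymethyl lactone F5 and silylation the silyl ether lactone F6. The lithium enolate of F6 is alkylated with F2 to the trans α-(biarylmethyl) lactone F7, and hydroxylation of its potassium enolate with the oxaziridine, anti to C9, gives the α-hydroxy lactone F8. DIBAL-H then gives the lactol F9, Et3SiH with BF3·OEt2 at −78 °C the bis-oxolane bis-silyl ether F10, TBAF the tetrabenzyl ether F11, and hydrogenolysis gives 34.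

Step 8 (enolate hydroxylation). What may go wrong: oxygen transfer on the face syn to C9, because the C7 aryl group shields the opposite face, which would give the C8′ epimer, and addition of the enolate to the sulfonimine by-product. Fallback that reverses the order of the two enolate reactions, setting out from 9 and returning at 13: 9 is hydroxylated first (KHMDS, oxaziridine) to the α-hydroxy lactone F12, whose configuration at C8′ does not matter, and silylated (TESCl, imidazole) to the triethylsilyl ether F13. The enolate of F13 (LDA, −78 °C) is then benzylated with 11 to the α-benzyl α-silyloxy lactone F14; if the lactone enolate prefers attack syn to C9, this order puts the benzyl group cis to C9. PPTS in MeOH removes the triethylsilyl group and gives 13.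

Step 21 (double ionic reduction). What may go wrong: a 1,2-shift in the C7′ benzylic cation next to the oxygen-bearing C8′ (ring expansion) before hydride capture, capture of the cation by the C9 ether oxygen with loss of silicon to give the 7′,9-ether, and reductive opening or epimerisation of the aryl oxolanes on warming. Fallback that removes the C7′ oxygen by a radical path, setting out from 30 and returning at 32: 30 with 1,1′-thiocarbonyldiimidazole and DMAP gives the imidazolyl thionocarbamate F15; Bu3SnH with AIBN in toluene at 90 °C (Barton–McCombie deoxygenation) gives the C7′-deoxy lactone F16; DIBAL-H at −78 °C gives the lactol F17; Et3SiH with BF3·OEt2 kept at −78 °C, now with only the lactol to reduce, gives 32.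

Further compounds
F1 | step 17 | biaryl benzylic alcohol: 17 with CH2OH in place of CHO | COc1cc(C[C@@]2(O)CO[C@H](c3cc(OC)c(OCc4ccccc4)c(-c4cc(CO)cc(OC)c4OCc4ccccc4)c3)[C@H]2CO[Si](c3ccccc3)(c3ccccc3)C(C)(C)C)ccc1OCc1ccccc1
F2 | step 17 | biaryl benzylic bromide: 17 with CH2Br in place of CHO | COc1cc(C[C@@]2(O)CO[C@H](c3cc(OC)c(OCc4ccccc4)c(-c4cc(CBr)cc(OC)c4OCc4ccccc4)c3)[C@H]2CO[Si](c3ccccc3)(c3ccccc3)C(C)(C)C)ccc1OCc1ccccc1
F3 | step 17 | syn aldol adduct of 3 and 20, methyl (3S)-3-[(S)-(4-benzyloxy-3-methoxyphenyl)(hydroxy)methyl]-4-[(S)-4-benzyl-2-oxooxazolidin-3-yl]-4-oxobutanoate | COC(=O)C[C@@H]([C@H](O)c1ccc(OCc2ccccc2)c(OC)c1)C(=O)N1[C@@H](Cc2ccccc2)COC1=O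
F4 | step 17 | (S)-4-benzyl-3-[(2S,3S)-2-(4-benzyloxy-3-methoxyphenyl)-5-oxooxolane-3-carbonyl]oxazolidin-2-one | C1C(=O)O[C@H](c2ccc(OCc3ccccc3)c(OC)c2)[C@H]1C(=O)N1[C@@H](Cc2ccccc2)COC1=O
F5 | step 17 | (4R,5S)-5-(4-benzyloxy-3-methoxyphenyl)-4-(hydroxymethyl)oxolan-2-one | C1C(=O)O[C@H](c2ccc(OCc3ccccc3)c(OC)c2)[C@H]1CO
F6 | step 17 | (4R,5S)-5-(4-benzyloxy-3-methoxyphenyl)-4-[(tert-butyldiphenylsilyloxy)methyl]oxolan-2-one | C1C(=O)O[C@H](c2ccc(OCc3ccccc3)c(OC)c2)[C@H]1CO[Si](c2ccccc2)(c2ccccc2)C(C)(C)C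
F7 | step 17 | trans α-(biarylmethyl) lactone: unit B lactone (C9′ carbonyl, O on C7) with 8′-H, C9 O-TBDPS, joined through C7′H2 to the unit A biaryl | COc1cc(C[C@@]2(O)CO[C@H](c3cc(OC)c(OCc4ccccc4)c(-c4cc(C[C@@H]5C(=O)O[C@H](c6ccc(OCc7ccccc7)c(OC)c6)[C@H]5CO[Si](c6ccccc6)(c6ccccc6)C(C)(C)C)cc(OC)c4OCc4ccccc4)c3)[C@H]2CO[Si](c3ccccc3)(c3ccccc3)C(C)(C)C)ccc1OCc1ccccc1
F8 | step 17 | α-hydroxy lactone: F7 with 8′-OH (cis to the C7 aryl) | COc1cc(C[C@@]2(O)CO[C@H](c3cc(OC)c(OCc4ccccc4)c(-c4cc(C[C@@]5(O)C(=O)O[C@H](c6ccc(OCc7ccccc7)c(OC)c6)[C@H]5CO[Si](c6ccccc6)(c6ccccc6)C(C)(C)C)cc(OC)c4OCc4ccccc4)c3)[C@H]2CO[Si](c3ccccc3)(c3ccccc3)C(C)(C)C)ccc1OCc1ccccc1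
F9 | step 17 | lactol of F8 (anomer mixture) | COc1cc(C[C@@]2(O)CO[C@H](c3cc(OC)c(OCc4ccccc4)c(-c4cc(C[C@@]5(O)C(O)O[C@H](c6ccc(OCc7ccccc7)c(OC)c6)[C@H]5CO[Si](c6ccccc6)(c6ccccc6)C(C)(C)C)cc(OC)c4OCc4ccccc4)c3)[C@H]2CO[Si](c3ccccc3)(c3ccccc3)C(C)(C)C)ccc1OCc1ccccc1
F10 | step 17 | bis-oxolane bis-silyl ether: both units (7S,8R,8′S), both 8′-OH free, both C9 O-TBDPS, four aryl O-benzyl | COc1cc(C[C@@]2(O)CO[C@H](c3cc(OC)c(OCc4ccccc4)c(-c4cc(C[C@@]5(O)CO[C@H](c6ccc(OCc7ccccc7)c(OC)c6)[C@H]5CO[Si](c6ccccc6)(c6ccccc6)C(C)(C)C)cc(OC)c4OCc4ccccc4)c3)[C@H]2CO[Si](c3ccccc3)(c3ccccc3)C(C)(C)C)ccc1OCc1ccccc1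
F11 | step 17 | tetrabenzyl ether of the target (four aryl O-benzyl, all alcohols free) | COc1cc(C[C@@]2(O)CO[C@H](c3cc(OC)c(OCc4ccccc4)c(-c4cc(C[C@@]5(O)CO[C@H](c6ccc(OCc7ccccc7)c(OC)c6)[C@H]5CO)cc(OC)c4OCc4ccccc4)c3)[C@H]2CO)ccc1OCc1ccccc1
F12 | step 8 | (4S,5S)-5-(4-benzyloxy-3-bromo-5-methoxyphenyl)-4-[(tert-butyldiphenylsilyloxy)methyl]-3-hydroxyoxolan-2-one (C3 epimers) | OC1C(=O)O[C@H](c2cc(OC)c(OCc3ccccc3)c(Br)c2)[C@H]1CO[Si](c2ccccc2)(c2ccccc2)C(C)(C)C
F13 | step 8 | triethylsilyl ether of F12 | CC[Si](CC)(CC)OC1C(=O)O[C@H](c2cc(OC)c(OCc3ccccc3)c(Br)c2)[C@H]1CO[Si](c2ccccc2)(c2ccccc2)C(C)(C)C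
F14 | step 8 | 13 with the tertiary alcohol as triethylsilyl ether | COc1cc(C[C@@]2(O[Si](CC)(CC)CC)C(=O)O[C@H](c3cc(OC)c(OCc4ccccc4)c(Br)c3)[C@H]2CO[Si](c3ccccc3)(c3ccccc3)C(C)(C)C)ccc1OCc1ccccc1
F15 | step 21 | 30 with the C7′ alcohol as O-(imidazol-1-ylthiocarbonyl) derivative | COc1cc(C[C@@]2(O)CO[C@H](c3cc(OC)c(OCc4ccccc4)c(-c4cc(C(OC(=S)n5ccnc5)[C@@]5(OCc6ccccc6)C(=O)O[C@H](c6ccc(OCc7ccccc7)c(OC)c6)[C@H]5CO[Si](c6ccccc6)(c6ccccc6)C(C)(C)C)cc(OC)c4OCc4ccccc4)c3)[C@H]2CO[Si](c3ccccc3)(c3ccccc3)C(C)(C)C)ccc1OCc1ccccc1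
F16 | step 21 | C7′-deoxy lactone: 30 with C7′H2 | COc1cc(C[C@@]2(O)CO[C@H](c3cc(OC)c(OCc4ccccc4)c(-c4cc(C[C@@]5(OCc6ccccc6)C(=O)O[C@H](c6ccc(OCc7ccccc7)c(OC)c6)[C@H]5CO[Si](c6ccccc6)(c6ccccc6)C(C)(C)C)cc(OC)c4OCc4ccccc4)c3)[C@H]2CO[Si](c3ccccc3)(c3ccccc3)C(C)(C)C)ccc1OCc1ccccc1
F17 | step 21 | lactol of F16 (anomer mixture) | COc1cc(C[C@@]2(O)CO[C@H](c3cc(OC)c(OCc4ccccc4)c(-c4cc(C[C@@]5(OCc6ccccc6)C(O)O[C@H](c6ccc(OCc7ccccc7)c(OC)c6)[C@H]5CO[Si](c6ccccc6)(c6ccccc6)C(C)(C)C)cc(OC)c4OCc4ccccc4)c3)[C@H]2CO[Si](c3ccccc3)(c3ccccc3)C(C)(C)C)ccc1OCc1ccccc1
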